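I read this flask at one moment: when 20% of the starting material is converted.

starting material 0.050 M; enzyme 0.01 mol%

    starting material + enzyme → target + enzyme, rate k1*[starting material]*[enzyme]/(1 + ([starting material]/Km1) + ([target]/Kp1)) (Km1 = 0.0708 M, Kp1 = 0.668 mM, k1 = 2.98 × 10⁵ M⁻¹ s⁻¹)
    starting material + enzyme → spent catalyst (k2 = 3.11 M⁻¹ s⁻¹)

- the form that holds most of the catalyst when 20% of the starting material are converted (spent catalyst / enzyme)
- its share of the catalyst then
- factor on the rate of making target when 20% of the starting material are converted if enzyme is charged twice over
- factor on the rate when 20% of the starting material are converted if enzyme is charged at 0.002 mol% instead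

My ledger is for the enzyme. Both steps carry [starting material]·[enzyme], so dividing one rate by the other cancels both. Each mole of target then costs s·D moles of enzyme. Here s is the second rate constant over the first, 1.04 × 10⁻⁵, and D is the denominator of the rate law of step one. The enzyme charge has dropped out.

The opening entry is the charge, 5.00 µM. The reading needs x = 10.0 mM of target. D is linear in target, rising from 1.71 at the start to 16.5 at the reading, so its mean is 9.12.

The debit is s times that mean times x, which is 0.952 µM. This is far less than x, so I count the conversion as target. I call this amount the toll: the enzyme turned into spent catalyst by the time a given amount of target has been made, the same in my ledger for the charges asked about.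

The books close with 4.05 µM of enzyme, which is 81.0% of the charge, and the toll as spent catalyst.

At equal conversion the rate follows the enzyme left. A doubled charge keeps 9.05 µM, a factor of 2.23. The charge of 0.002 mol% is 1.00 µM, which keeps 0.0481 µM, a factor of 0.0119.

The forecast gives enzyme at 81%, and factors of 2.24 and 0.012. It calls the last rate “very sensitive to the exact loss”.

The simulation reaches the reading at 1.57 s, with enzyme at 81.0%, and gives factors of 2.24 and 0.0119.

In this flask the toll is 19.0% of the charge, and the run shows 19.0% as spent catalyst. In the flask charged at 0.002 mol%, the same toll is 95.2% of the charge, and its run shows 95.2% as spent catalyst at the same conversion. The loss to spent catalyst is one part of what shapes the rate in this flask. With that loss taken away, the rate at the reading is 1.23 times the actual one, and the apparent order in enzyme goes from 1.2 to 1.0.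

The constants used here were drawn at random within sensible limits; the run is a simulation.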